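The teal run had flattened by its first reading at 0.500 d, and so had the green one, so time was not what I needed from them.

| setting | teal | green | flask |
|---|---|---|---|
| Q | 0.50 M | 0.50 M | 0.50 M |
| D | 0.17 M | 0.26 M | 0.350 M |
| G | 0.10 M | 0.10 M | 0.100 M |
| remark | run made earlier | run made earlier |  |
| time |  |  | 5.0 d |

| run | time / d | J / % | L / % | Q / % |
|---|---|---|---|---|
| teal | 0.500 | 14.9 | 3.2 | 80.6 |
| teal | 1.25 | 15.8 | 3.1 | 80.5 |
| teal | 2.50 | 14.7 | 5.1 | 81.7 |
| teal | 4.00 | 15.5 | 3.1 | 82.1 |
| green | 0.500 | 25.7 | 6.2 | 68.3 |
| green | 1.25 | 26.4 | 5.2 | 67.9 |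
| green | 2.50 | 27.7 | 6.8 | 67.9 |
| green | 4.00 | 23.5 | 8.0 | 66.7 |

(each reading ± 1 percentage point)

- J present at 5.0 d, in percent of the Q charged
- L present at 5.0 d, in percent of the Q charged

- the earlier runs were read with a standard deviation of 1 percentage point

Reading the rows down, I saw no steady drift of Q in either run. Reading across, J, L and Q summed to about the whole charge of Q. I took D to be the limiting reagent, one D per Q, and gave the D not found on Q to G.

At any moment G's rate of taking D over Q's is S·cG/cQ, with S the selectivity factor 6.89. That comparison drifts as G and Q fall, and it integrates to this rule for Q and G drawing on the same D: the fraction of G left equals the fraction of Q left raised to S. I read S from the teal means, where my balance left G 0.0239 M. The same balance on the green means leaves G 0.00150 M, too little to read against the scatter.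

In the flask, D exceeds G by 0.250 M, which would take half of Q. The rule then leaves G 0.844%, so I expected 50.2% of Q in J plus L. The forecast gave J 37% and L 9.2%, together 46.2%, less than mine, on the ground that “Conversion rises slightly faster than D”.

    Q + D → J (k = 0.490 /M/h)
    G + D → X (k = 2.90 /M/h)
    D → Z (k = 0.00670 /h)
    J ⇌ L (K = 0.270, k = 0.0770 /h)

At 0.500 d the flask held D at 7.48% of its charge, X 0.0967 M and J 35.3%, with Q and G both drawing on D. At 2.50 d D stood at 0.00880% of its charge, and at 5.0 d J was 38.2%, L 10.3% and Z 0.00909 M. The fraction of Q left in the flask, 51%, raised to S gives G 1.03% of its charge, and the flask held 2.0%. For the neighbour with 0.17 M of G, S puts Q left at 62.4%. That neighbour ended with Q 63.0%.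

Readings and results stem from a simulated flask on assumed constants; scatter was added.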